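The route rests on cutting the C5–C5' biaryl bond. This bond sits ortho to the phenolic oxygens O4 and O4' of two nearly indistinguishable guaiacol rings (ring A from capsaicin, ring B from dihydrocapsaicin). Because both oxygens flank the bond, one diisopropylsilicon atom can bridge them, so cross-coupling becomes an intramolecular event. In one operation palladium converts C5'–Br of ring B and C5–H of ring A into the biaryl bond and closes a seven-membered dibenzodioxasilepine. The precursor is the mixed bis(aryloxy)diisopropylsilane of capsaicin and 5-bromodihydrocapsaicin. Bromine is placed on the saturated monomer so that the alkene never meets an electrophilic halogen. Fluoride then frees the biphenol.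

Key step: step 3

Assumption: capsaicin numbering is used on both rings (C1 bears CH2N, C3 OMe, C4 O), unprimed atoms belong to ring A and primed atoms to ring B, and both monomers are bought as pure single compounds, not as the natural capsaicinoid mixture.

Step 1
Reactants: 1 dihydrocapsaicin
Product: 2 5-bromodihydrocapsaicin
Conditions: NBS (1.0 equiv), i-Pr2NH (10 mol %), CH2Cl2, 0 °C, dark
Reagents that add atoms: N-bromosuccinimide, O=C1CCC(=O)N1Br
Why: Electrophilic aromatic substitution (amine-catalysed ortho-bromination of a phenol with NBS): the free C4–OH is the strongest director, its para position C1 is blocked by the CH2N arm and one ortho position C3 by OMe, so bromine should enter at C5, and the saturated chain and the amide offer no competing site.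

Step 2
Reactants: 2 5-bromodihydrocapsaicin; 3 dichlorodiisopropylsilane; 4 capsaicin
Product: 6 capsaicin/5-bromodihydrocapsaicin diisopropylsilyl bis-ether, via aryloxychlorodiisopropylsilane 5 (not isolated)
Conditions: (a) slow addition of 2 to 3 (4 equiv), Et3N (1.5 equiv), CH2Cl2, 0 °C to rt, then volatiles and excess 3 stripped under high vacuum; (b) 4 (1.0 equiv), imidazole (2.5 equiv), DMF, rt; chromatography on Et3N-deactivated silica
Reagents that add atoms: dichlorodiisopropylsilane (3), CC(C)[Si](Cl)(Cl)C(C)C
Why: Stepwise nucleophilic substitution at silicon (silyl ether formation): the hindered, more acidic bromophenol meets a large excess of the dichlorosilane so that only one chloride is displaced, and once the excess is removed the remaining Si–Cl bond is taken by the less hindered phenol of capsaicin under imidazole catalysis, with amide N–H and alkene as bystanders.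

Step 3
Reactants: 6 capsaicin/5-bromodihydrocapsaicin diisopropylsilyl bis-ether
Product: 7 cyclic diisopropylsilylene ketal of the target biphenol
Conditions: Pd(OAc)2 (10 mol %), PCy3·HBF4 (20 mol %), CsOPiv (2.5 equiv, dried), 4 Å MS, toluene (0.01–0.02 M), 110 °C, Ar
Reagents that add atoms: none
Why: Zerovalent palladium formed from Pd(OAc)2 and PCy3 inserts into C5'–Br of ring B, bromide is exchanged for pivalate, and the O4'–Si–O4 bridge holds the divalent arylpalladium beside C5–H of ring A, which is broken by pivalate-assisted concerted metalation–deprotonation before reductive elimination forges C5–C5'. The closest known reaction type is the palladium-catalysed intramolecular direct C–H arylation of silicon-tethered bis(aryloxy)silanes, a member of the carboxylate-assisted direct arylation family. The single new ring, the seven-membered dibenzo[d,f][1,3,2]dioxasilepine, closes by reductive elimination from an eight-membered palladacycle (Pd, C5', C4', O, Si, O, C4, C5). No stereocentre is created, the E-alkene is not involved, and the biaryl axis has only the two oxygens as ortho substituents, so it is no stable stereoelement once the bridge is gone. Site selectivity on ring A is secured because C3 bears OMe, which leaves C5 as the only C–H ortho to the silyloxy oxygen and the only one the tethered metal can reach, and homo-coupling is excluded because each molecule holds exactly one bromide and one partner ring. Heck addition, alkene migration and amide N-arylation are disfavoured by high dilution, the remote unactivated disubstituted alkene, the apolar solvent and a monophosphine that does not promote C–N coupling, while dry CsOPiv (which forms no water) and sieves protect the Si–O bonds, and bromide is kept instead of iodide because accumulating iodide slows carboxylate-assisted C–H cleavage.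

Step 4
Reactants: 7 cyclic diisopropylsilylene ketal of the target biphenol
Product: 8 6'',7''-dihydro-5',5'''-dicapsaicin
Conditions: HF·pyridine, pyridine/THF, 0 °C to rt, polyethylene vessel, Ar; aq. NaHCO3 quench
Reagents that add atoms: none
Why: Fluoride-mediated silyl ether cleavage: formation of two strong Si–F bonds releases both aryloxy groups, the mildly acidic medium keeps the electron-rich biphenol protonated and so guards it against aerobic oxidation, and alkene and amides are inert.

Compound list
1 | dihydrocapsaicin, N-(4-hydroxy-3-methoxybenzyl)-8-methylnonanamide | COc1cc(CNC(=O)CCCCCCC(C)C)ccc1O | starting material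
2 | 5-bromodihydrocapsaicin, N-(3-bromo-4-hydroxy-5-methoxybenzyl)-8-methylnonanamide | COc1cc(CNC(=O)CCCCCCC(C)C)cc(Br)c1O | intermediate
3 | dichlorodiisopropylsilane | CC(C)[Si](Cl)(Cl)C(C)C | starting material
4 | capsaicin, (E)-N-(4-hydroxy-3-methoxybenzyl)-8-methylnon-6-enamide | COc1cc(CNC(=O)CCCC/C=C/C(C)C)ccc1O | starting material
5 | N-{3-bromo-4-[chloro(diisopropyl)silyloxy]-5-methoxybenzyl}-8-methylnonanamide (crude chlorosilane) | COc1cc(CNC(=O)CCCCCCC(C)C)cc(Br)c1O[Si](Cl)(C(C)C)C(C)C | intermediate
6 | diisopropylsilyl bis-ether joining O4 of capsaicin (E-alkene) and O4' of 5-bromodihydrocapsaicin | COc1cc(CNC(=O)CCCC/C=C/C(C)C)ccc1O[Si](C(C)C)(C(C)C)Oc1c(Br)cc(CNC(=O)CCCCCCC(C)C)cc1OC | intermediate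
7 | 6,6-diisopropyl-4,8-dimethoxydibenzo[d,f][1,3,2]dioxasilepine bearing CH2NH-(E)-8-methylnon-6-enoyl at C2 and CH2NH-8-methylnonanoyl at C10 | COc1cc(CNC(=O)CCCC/C=C/C(C)C)cc2c1O[Si](C(C)C)(C(C)C)Oc1c(OC)cc(CNC(=O)CCCCCCC(C)C)cc1-2 | intermediate
8 | 6'',7''-dihydro-5',5'''-dicapsaicin (E-alkene) | COc1cc(CNC(=O)CCCC/C=C/C(C)C)cc(-c2cc(CNC(=O)CCCCCCC(C)C)cc(OC)c2O)c1O | target

Total step count: 4
Longest linear sequence: 4 steps (1 → 2 → 6 → 7 → 8)

Steps most likely to fail

**Step 3 (key step).**
- What may go wrong: cleavage of the Si–O bridge by adventitious water or by the base at 110 °C before the C–H bond is broken, hydrodebromination of ring B, or palladium hydride-induced migration of the alkene.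
- Fallback: an intermolecular Suzuki–Miyaura cross-coupling in which each ring carries its own handle, so that cross-selectivity comes from the boron/halogen pairing and not from a tether.
- It sets out from 2 and 4 and comes back to the route at 8.
- Phenol 2 is capped with MOMCl and i-Pr2NEt in CH2Cl2 to give the MOM ether F1.
- Miyaura borylation (B2pin2, PdCl2(dppf), KOAc, dioxane, 80 °C) turns F1 into the pinacol boronate F2.
- Capsaicin 4 is iodinated as its phenolate (NaI, NaOH, slow addition of aqueous NaOCl, MeOH, 0 °C). Under these conditions the ring should react far faster than an unactivated disubstituted alkene, giving 5-iodocapsaicin F3.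
- Coupling of F2 with F3 (Pd(OAc)2, SPhos, K3PO4, dioxane/H2O, 80 °C) should give the mono-MOM biaryl F4.
- HCl in MeOH at rt removes the acetal and delivers 8.

**Step 2.**
- What may go wrong: double displacement at silicon or imidazole-promoted exchange of aryloxy groups, which scrambles the mixed bis-ether into the two symmetrical ones, and hydrolysis of the crude chlorosilane during the solvent change.
- Fallback: the bridge is built from a monofunctional silane, and the second leaving group is unmasked only afterwards, so that only one Si–O bond can form at a time.
- It sets out from 2 and comes back at 6.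
- Phenol 2 is silylated with chlorodiisopropylsilane (i-Pr2SiHCl, imidazole, CH2Cl2, rt) to give the hydrosilyl ether F5, which can be purified.
- One equivalent of NBS in CH2Cl2 at 0 °C converts Si–H into Si–Br and gives the bromosilane F6.
- Once the NBS is consumed, 4 and imidazole are added to the same flask to give 6.

**Step 1.**
- What may go wrong: attack of bromine para to the methoxy group (C6), a second bromination, or ipso attack at C1 with loss of the amidomethyl arm.
- Fallback: the C5–Br bond is bought in place and the amide is built afterwards.
- This branch makes 1 unnecessary. It starts from commercial 5-bromovanillin F7 instead of from a numbered compound and comes back at 2.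
- Condensation with NH2OH·HCl and NaOAc in EtOH/H2O gives the oxime F8.
- Zn dust in AcOH at rt reduces the oxime without touching the aryl bromide and gives 5-bromovanillylamine F9.
- N-selective amide coupling with commercial 8-methylnonanoic acid F10 (EDC·HCl, HOBt, i-Pr2NEt, DMF, rt) gives 2.

Further compounds
F1 | step 3 | N-[3-bromo-5-methoxy-4-(methoxymethoxy)benzyl]-8-methylnonanamide | COCOc1c(Br)cc(CNC(=O)CCCCCCC(C)C)cc1OC
F2 | step 3 | N-[3-methoxy-4-(methoxymethoxy)-5-(4,4,5,5-tetramethyl-1,3,2-dioxaborolan-2-yl)benzyl]-8-methylnonanamide | COCOc1c(OC)cc(CNC(=O)CCCCCCC(C)C)cc1B2OC(C)(C)C(C)(C)O2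
F3 | step 3 | 5-iodocapsaicin, (E)-N-(4-hydroxy-3-iodo-5-methoxybenzyl)-8-methylnon-6-enamide | COc1cc(CNC(=O)CCCC/C=C/C(C)C)cc(I)c1O
F4 | step 3 | mono-MOM ether (on O4' of ring B) of the target biphenol | COCOc1c(OC)cc(CNC(=O)CCCCCCC(C)C)cc1-c2cc(CNC(=O)CCCC/C=C/C(C)C)cc(OC)c2O
F5 | step 2 | N-{3-bromo-4-[(diisopropylsilyl)oxy]-5-methoxybenzyl}-8-methylnonanamide | COc1cc(CNC(=O)CCCCCCC(C)C)cc(Br)c1O[SiH](C(C)C)C(C)C
F6 | step 2 | N-{3-bromo-4-[bromo(diisopropyl)silyloxy]-5-methoxybenzyl}-8-methylnonanamide | COc1cc(CNC(=O)CCCCCCC(C)C)cc(Br)c1O[Si](Br)(C(C)C)C(C)C
F7 | step 1 | 5-bromovanillin (commercial) | COc1cc(C=O)cc(Br)c1O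
F8 | step 1 | (E)-5-bromovanillin oxime | COc1cc(/C=N/O)cc(Br)c1O
F9 | step 1 | 5-bromovanillylamine | COc1cc(CN)cc(Br)c1O
F10 | step 1 | 8-methylnonanoic acid (commercial) | CC(C)CCCCCCC(=O)O
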